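Ring C of the isoflavan is cut at C2, the unsubstituted methylene flanked by O1 and C3. A 2-hydroxydeoxybenzoin already holds ring A, the C4 carbonyl, the C3 methylene and ring B, so one formamide-acetal carbon inserted between the phenolic oxygen and the doubly activated C3 methylene forges C2–C3 and O1–C2 and closes the pyranone in one operation. The precursor is the benzyl ketone made from 3,4-dimethoxyphenol and 2-benzyloxy-3,4-dimethoxyphenylacetonitrile; the benzyl ether masks the ring B phenol that later becomes the quinone. Transfer hydrogenation with dynamic kinetic resolution then sets C3 as S, hydrogenolysis removes C4–OH and benzyl, and phenol oxidation gives the quinone.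

Key step: step 4

Assumption: the configuration encoded in the target SMILES is read as 3S. The S,S ligand is chosen because this catalyst class converts aryl ketones into S carbinols; its antipode would be taken if the induction proved opposite in this series.

Design remark: the ring B oxygen must be blocked during ring closure, since a free hydroxyl there would close a 3-aroylbenzofuran. Benzyl is kept because it leaves in the same hydrogenation that removes C4–OH. Benzyl ethers are not expected to survive hot BF3·OEt2 or Fries conditions, so the ketone is assembled from the nitrile under cold Hoesch conditions, which also saves the hydrolysis to the arylacetic acid.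

Step 1
Reactants: 1 2-hydroxy-3,4-dimethoxybenzaldehyde
Product: 2 2-(benzyloxy)-3,4-dimethoxybenzaldehyde
Conditions: BnBr, K2CO3, DMF, 60 °C
Reagents that add atoms: benzyl bromide, BrCc1ccccc1
Why: Williamson ether synthesis, in which the phenoxide of 1 displaces bromide from benzyl bromide by SN2, warming in DMF overcoming the hydrogen bond to the aldehyde and the flanking methoxy group.

Step 2
Reactants: 2 2-(benzyloxy)-3,4-dimethoxybenzaldehyde
Product: 4 2-[2-(benzyloxy)-3,4-dimethoxyphenyl]acetonitrile, via N-formyl tosylenamine 3 (not isolated)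
Conditions: TosMIC, t-BuOK, DME, −50 °C; then MeOH, reflux
Reagents that add atoms: p-toluenesulfonylmethyl isocyanide (TosMIC), [C-]#[N+]CS(=O)(=O)c1ccc(C)cc1
Why: van Leusen reductive cyanation, in which the TosMIC anion adds to the aldehyde, the oxazoline formed opens to formamide 3, and methanolysis removes the formyl group and the sulfinate so that the ketenimine tautomerises to the arylacetonitrile, all under basic conditions that leave the benzyl and methyl ethers alone.

Step 3
Reactants: 4 2-[2-(benzyloxy)-3,4-dimethoxyphenyl]acetonitrile; 5 3,4-dimethoxyphenol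
Product: 7 2-[2-(benzyloxy)-3,4-dimethoxyphenyl]-1-(2-hydroxy-4,5-dimethoxyphenyl)ethan-1-one, via ketiminium chloride 6 (not isolated)
Conditions: ZnCl2, HCl (g), Et2O, 0 °C; then H2O, 90 °C
Reagents that add atoms: water, O
Why: Houben–Hoesch acylation, in which the nitrile activated by HCl and ZnCl2 attacks 5 at C6, the position ortho to the hydroxyl and para to the 3-methoxy group, and hydrolysis of iminium salt 6 gives the ketone, the cold ethereal medium being chosen so that the benzyl ether survives.

Step 4
Reactants: 7 2-[2-(benzyloxy)-3,4-dimethoxyphenyl]-1-(2-hydroxy-4,5-dimethoxyphenyl)ethan-1-one; 8 N,N-dimethylformamide dimethyl acetal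
Product: 11 3-[2-(benzyloxy)-3,4-dimethoxyphenyl]-6,7-dimethoxy-4H-chromen-4-one, via enaminone 9 (not isolated), via 2-(dimethylamino)chromanone 10 (not isolated)
Conditions: Me2NCH(OMe)2 (3 equiv), toluene, 100 °C
Reagents that add atoms: N,N-dimethylformamide dimethyl acetal, COC(OC)N(C)C
Why: The acetal ionises to a methoxyiminium ion and methoxide, which enolises the ketone at its only acidic carbon, the C3 methylene flanked by the C4 carbonyl and ring B; aminomethylenation of this enolate with loss of two methanol gives enaminone 9 and forms C2–C3. The hydrogen-bonded ring A phenol then adds to the β-carbon of the vinylogous amide and aminal 10 expels dimethylamine, forming O1–C2 and closing ring C by a 6-endo-trig addition–elimination that ends in the conjugated 4-pyranone. The closest known reaction type is the formamide-acetal annulation of 2-hydroxydeoxybenzoins to isoflavones, applied here to a new substrate. No stereocentre is created. The step needs only chemoselectivity: there is a single enolisable CH2, the ring A hydroxyl cyclises intramolecularly faster than the acetal can O-methylate it, and the ring B oxygen is capped as its benzyl ether so that the competing five-membered closure to a 3-aroylbenzofuran is excluded.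

Step 5
Reactants: 11 3-[2-(benzyloxy)-3,4-dimethoxyphenyl]-6,7-dimethoxy-4H-chromen-4-one
Product: 13 (3S,4S)-3-[2-(benzyloxy)-3,4-dimethoxyphenyl]-6,7-dimethoxy-3,4-dihydro-2H-chromen-4-ol, via isoflavanone 12 (not isolated)
Conditions: RuCl[(S,S)-TsDPEN](p-cymene) (5 mol %), HCO2H/Et3N (5:2), EtOAc, 40 °C
Reagents that add atoms: none
Why: Asymmetric transfer hydrogenation with dynamic kinetic resolution, in which the ruthenium hydride first reduces C2=C3 of the vinylogous ester in the conjugate sense to isoflavanone 12, whose C3 epimerises through the enol in the presence of Et3N, and the S,S catalyst then reduces the carbonyl of the 3S ketone faster, anti to the aryl group, so that C4 (S, catalyst control through the interaction of ring A with the p-cymene ligand) and C3 (S, by the resolution) should emerge cis.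

Step 6
Reactants: 13 (3S,4S)-3-[2-(benzyloxy)-3,4-dimethoxyphenyl]-6,7-dimethoxy-3,4-dihydro-2H-chromen-4-ol
Product: 15 6-[(3S)-6,7-dimethoxy-3,4-dihydro-2H-chromen-3-yl]-2,3-dimethoxyphenol, via debenzylated diol 14 (not isolated)
Conditions: H2 (1 atm), 10% Pd/C, EtOH/AcOH, rt
Reagents that add atoms: none
Why: Catalytic hydrogenolysis, in which the aryl benzyl ether is cleaved first to diol 14 and the C4–O bond, benzylic to ring A and activated by the para 7-methoxy group and by O1, is then cleaved on the metal surface without a free carbocation, so that C3, which takes no part, should keep its S configuration.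

Step 7
Reactants: 15 6-[(3S)-6,7-dimethoxy-3,4-dihydro-2H-chromen-3-yl]-2,3-dimethoxyphenol
Product: 16 5-[(3S)-6,7-dimethoxy-3,4-dihydro-2H-chromen-3-yl]-2,3-dimethoxycyclohexa-2,5-diene-1,4-dione
Conditions: (KSO3)2NO, KH2PO4, H2O/acetone, rt
Reagents that add atoms: potassium nitrosodisulfonate (KSO3)2NO, [O]N(S(=O)(=O)[O-])S(=O)(=O)[O-].[K+].[K+]
Why: Teuber oxidation, in which one nitrosodisulfonate radical abstracts the phenolic hydrogen and a second adds at the free para position C5' to give the para-quinone after loss of imidodisulfonate, while ring A carries no free hydroxyl and the buffered neutral medium leaves C3 untouched.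

Compound list
1 | 2-hydroxy-3,4-dimethoxybenzaldehyde | COc1ccc(C=O)c(O)c1OC | starting material
2 | 2-(benzyloxy)-3,4-dimethoxybenzaldehyde | COc1ccc(C=O)c(OCc2ccccc2)c1OC | intermediate
3 | N-{2-[2-(benzyloxy)-3,4-dimethoxyphenyl]-1-[(4-methylphenyl)sulfonyl]ethenyl}formamide (alkene geometry undefined; present as its potassium salt) | O=CNC(=Cc1ccc(OC)c(OC)c1OCc1ccccc1)S(=O)(=O)c1ccc(C)cc1 | intermediate (not isolated)
4 | 2-[2-(benzyloxy)-3,4-dimethoxyphenyl]acetonitrile | COc1ccc(CC#N)c(OCc2ccccc2)c1OC | intermediate
5 | 3,4-dimethoxyphenol | COc1ccc(O)cc1OC | starting material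
6 | 2-[2-(benzyloxy)-3,4-dimethoxyphenyl]-1-(2-hydroxy-4,5-dimethoxyphenyl)ethan-1-iminium chloride | COc1ccc(CC(=[NH2+])c2cc(OC)c(OC)cc2O)c(OCc2ccccc2)c1OC.[Cl-] | intermediate (not isolated)
7 | 2-[2-(benzyloxy)-3,4-dimethoxyphenyl]-1-(2-hydroxy-4,5-dimethoxyphenyl)ethan-1-one | COc1ccc(CC(=O)c2cc(OC)c(OC)cc2O)c(OCc2ccccc2)c1OC | intermediate
8 | N,N-dimethylformamide dimethyl acetal | COC(OC)N(C)C | starting material
9 | 2-[2-(benzyloxy)-3,4-dimethoxyphenyl]-3-(dimethylamino)-1-(2-hydroxy-4,5-dimethoxyphenyl)prop-2-en-1-one (alkene geometry undefined) | COc1ccc(C(=CN(C)C)C(=O)c2cc(OC)c(OC)cc2O)c(OCc2ccccc2)c1OC | intermediate (not isolated)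
10 | 3-[2-(benzyloxy)-3,4-dimethoxyphenyl]-2-(dimethylamino)-6,7-dimethoxy-2,3-dihydro-4H-chromen-4-one (configuration undefined) | COc1ccc(C2C(N(C)C)Oc3cc(OC)c(OC)cc3C2=O)c(OCc2ccccc2)c1OC | intermediate (not isolated)
11 | 3-[2-(benzyloxy)-3,4-dimethoxyphenyl]-6,7-dimethoxy-4H-chromen-4-one | COc1ccc(C2=COc3cc(OC)c(OC)cc3C2=O)c(OCc2ccccc2)c1OC | intermediate
12 | rac-3-[2-(benzyloxy)-3,4-dimethoxyphenyl]-6,7-dimethoxy-2,3-dihydro-4H-chromen-4-one (C3 epimerising) | COc1ccc(C2COc3cc(OC)c(OC)cc3C2=O)c(OCc2ccccc2)c1OC | intermediate (not isolated)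
13 | (3S,4S)-3-[2-(benzyloxy)-3,4-dimethoxyphenyl]-6,7-dimethoxy-3,4-dihydro-2H-chromen-4-ol (cis) | COc1ccc([C@H]2COc3cc(OC)c(OC)cc3[C@H]2O)c(OCc2ccccc2)c1OC | intermediate
14 | (3S,4S)-3-(2-hydroxy-3,4-dimethoxyphenyl)-6,7-dimethoxy-3,4-dihydro-2H-chromen-4-ol (cis) | COc1ccc([C@H]2COc3cc(OC)c(OC)cc3[C@H]2O)c(O)c1OC | intermediate (not isolated)
15 | 6-[(3S)-6,7-dimethoxy-3,4-dihydro-2H-chromen-3-yl]-2,3-dimethoxyphenol | COc1ccc([C@H]2COc3cc(OC)c(OC)cc3C2)c(O)c1OC | intermediate
16 | 5-[(3S)-6,7-dimethoxy-3,4-dihydro-2H-chromen-3-yl]-2,3-dimethoxycyclohexa-2,5-diene-1,4-dione | COC1=C(OC)C(=O)C([C@H]2COc3cc(OC)c(OC)cc3C2)=CC1=O | target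

Total step count: 7. Longest linear sequence: 7 steps (1 to 16).

Steps most likely to fail

Step 3. The acidic medium may strip the benzyl ether, the activated nitrile may be captured at the phenolic oxygen instead of at carbon, or the iminium salt may hydrolyse sluggishly. The fallback joins the rings by an organometallic ketone synthesis without acid; it sets out from 4 and 5 and comes back at 7. Nitrile 4 is hydrolysed (KOH, aqueous EtOH, reflux, then acidification) to 2-[2-(benzyloxy)-3,4-dimethoxyphenyl]acetic acid F1, which is converted (CDI, then MeNHOMe·HCl, CH2Cl2) into 2-[2-(benzyloxy)-3,4-dimethoxyphenyl]-N-methoxy-N-methylacetamide F2. Phenol 5 is brominated ortho to the hydroxyl and para to the 3-methoxy group (NBS, MeCN, 0 °C) to 2-bromo-4,5-dimethoxyphenol F3 and protected (MOMCl, i-Pr2NEt, CH2Cl2) as 1-bromo-4,5-dimethoxy-2-(methoxymethoxy)benzene F4. Bromine–lithium exchange of F4 (n-BuLi, THF, −78 °C) and addition of the aryllithium to F2 at −78 °C should give 2-[2-(benzyloxy)-3,4-dimethoxyphenyl]-1-[4,5-dimethoxy-2-(methoxymethoxy)phenyl]ethan-1-one F5. HCl in MeOH at room temperature then removes the acetal while leaving the benzyl ether, giving 7.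

Step 5. Conjugate reduction of the vinylogous ester may stall, or carbonyl reduction may outrun the epimerisation at C3, so that the alkene survives or cis selectivity and enantiomeric purity erode. The fallback separates the two reductions; it sets out from 11 and comes back at 13. Isoflavone 11 is reduced in the 1,4 sense with LiBH(s-Bu)3 (THF, −78 °C) and racemic isoflavanone 12 is isolated. Compound 12 is then submitted alone to RuCl[(S,S)-TsDPEN](p-cymene) with HCO2H/Et3N, so that the catalyst has only the ketone reduction with dynamic kinetic resolution to perform. This fallback makes no compound outside the list (F0).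

Step 6. Cleavage of the C4–O bond may stop once the benzyl ether has gone, or acid-assisted dehydration across C3–C4 followed by hydrogenation may erode the configuration at C3. The fallback passes through the cyclic benzylic ether; it sets out from 13 and comes back at 15. Neutral hydrogenation (H2, 10% Pd/C, EtOAc, rt) removes only the benzyl group and diol 14 is isolated. A trace of HCl in EtOH at room temperature closes the free phenol onto C4 to the cis-fused (6aS,11aS)-2,3,9,10-tetramethoxy-6a,11a-dihydro-6H-[1]benzofuro[3,2-c]chromene F6, with C3 (now C6a) untouched. Hydrogenolysis of its benzylic aryl ether bond (H2, 10% Pd/C, AcOH, 50 °C) should open the five-membered ring to 15. The same pterocarpan is the species expected if the freed phenol closes onto C4 during step 6 itself, so both paths converge.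

Further compounds
F1 | step 3 | 2-[2-(benzyloxy)-3,4-dimethoxyphenyl]acetic acid | COc1ccc(CC(=O)O)c(OCc2ccccc2)c1OC
F2 | step 3 | 2-[2-(benzyloxy)-3,4-dimethoxyphenyl]-N-methoxy-N-methylacetamide | COc1ccc(CC(=O)N(C)OC)c(OCc2ccccc2)c1OC
F3 | step 3 | 2-bromo-4,5-dimethoxyphenol | COc1cc(O)c(Br)cc1OC
F4 | step 3 | 1-bromo-4,5-dimethoxy-2-(methoxymethoxy)benzene | COCOc1cc(OC)c(OC)cc1Br
F5 | step 3 | 2-[2-(benzyloxy)-3,4-dimethoxyphenyl]-1-[4,5-dimethoxy-2-(methoxymethoxy)phenyl]ethan-1-one | COCOc1cc(OC)c(OC)cc1C(=O)Cc1ccc(OC)c(OC)c1OCc1ccccc1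
F0 | step 5 | none | none
F6 | step 6 | (6aS,11aS)-2,3,9,10-tetramethoxy-6a,11a-dihydro-6H-[1]benzofuro[3,2-c]chromene | COc1ccc2[C@H]3COc4cc(OC)c(OC)cc4[C@H]3Oc2c1OC
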